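A direct plan would C-acylate 2,4,6-trihydroxytoluene A1 to the isovaleryl ketone A2 and would then differentiate the hydroxyls of A2 by a protect–methylate–deprotect sequence to reach the terminal monomer A3 as the nucleophilic partner. A second, unsubstituted triol ring would be formylated twice to the dialdehyde A4 and then A4 would be acylated to the diformyl ketone A5 so that A5 could finally be joined with two A3 by an acid-catalysed reductive arylmethylation.
Its weakest steps would be:
- the hydroxyl differentiation, which would spend three steps on one O-methyl group and would depend on an alkylating agent choosing between two chelated ortho-hydroxyls;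
- the Friedel–Crafts acylation of A4, whose last ring position is deactivated by two formyl groups;
- the closing double reductive coupling, a reaction without precedent that would be run on both finished fragments, where triarylmethane formation or aldehyde reduction would destroy them.

**Plan of the new route**
Terminal ring numbering: C-1 (OMe), C-2 (Me), C-3 (OH), C-4 (CH2 bridge), C-5 (OH), C-6 (isovaleryl). The retrosynthesis cuts C-3–C-4 and C-5–C-6 in both terminal rings.
Enabling feature: each bridge joins a ring B carbon ortho to a phenol oxygen with C-4, and C-4 is flanked by the oxygen-bearing C-5. The unit O(ring B)–C-5(=O)–C-4–CH2–C(ring B) is therefore a 3,4-dihydrocoumarin lactone fused to ring B. C-3, C-2, C-1 and C-6 with their O, Me, OMe and acyl are C-2, C-3, C-4 and C-5 of 6-isobutyl-4-methoxy-3-methyl-2-pyranone, whose C-6 and ring oxygen become the isovaleryl C=O.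
Ring B is bought, acylated and annulated with two acrylic acids; both terminal rings arise last and at once from two pyranones.
The O-methyl site is fixed on a pyranone with a single hydroxyl, so no phenol differentiation is needed. No formyl group is made, so no deactivated ring is acylated. The bridges are never formed by joining two arenes, so no reductive coupling occurs.
The target is achiral; overall the acylated ring B, two acrylic acids and two pyranones give the target and two H2O.

Key step: step 6

Assumption: in step 2 the two propanoic arms close on the ring B oxygens para and ortho to the ketone, leaving the ketone-chelated OH free; the other closure isomer has the same carbon skeleton and would give the same product in step 6.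

Step 1
Reactants: 1 benzene-1,3,5-triol (phloroglucinol); 2 3-methylbutanoyl chloride (isovaleryl chloride)
Product: 3 3-methyl-1-(2,4,6-trihydroxyphenyl)butan-1-one
Conditions: AlCl3 (4 equiv), PhNO2/CH2Cl2, 0 → 40 °C; ice/aq. HCl
Reagents that add atoms: none
Why: Friedel–Crafts C-acylation of the threefold-symmetric triol, which should stop after one acyl group because the chelated aryl ketone deactivates the ring.

Step 2
Reactants: 3 3-methyl-1-(2,4,6-trihydroxyphenyl)butan-1-one; 4 prop-2-enoic acid (acrylic acid)
Product: 5 5-hydroxy-6-(3-methylbutanoyl)-3,4,9,10-tetrahydro-2H,8H-pyrano[2,3-f]chromene-2,8-dione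
Conditions: 4 (5 equiv), 4-MeC6H4SO3H·H2O (0.3 equiv), BHT (1 mol %), PhCl, 125 °C, Dean–Stark
Reagents that add atoms: none
Why: acid-catalysed hydroarylation of acrylic acid (conjugate Friedel–Crafts alkylation) at the only two free ring positions, each followed by lactonisation of the new propanoic acid onto a neighbouring phenol to give a 3,4-dihydrocoumarin ring.

Step 3
Reactants: 5 5-hydroxy-6-(3-methylbutanoyl)-3,4,9,10-tetrahydro-2H,8H-pyrano[2,3-f]chromene-2,8-dione
Product: 6 5-[(tert-butyldimethylsilyl)oxy]-6-{1-[(tert-butyldimethylsilyl)oxy]-3-methylbut-1-en-1-yl}-3,4,9,10-tetrahydro-2H,8H-pyrano[2,3-f]chromene-2,8-dione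
Conditions: TBSOTf (2.4 equiv), Et3N (3.5 equiv), CH2Cl2, 0 → 25 °C
Reagents that add atoms: tert-butyldimethylsilyl trifluoromethanesulfonate, CC(C)(C)[Si](C)(C)OS(=O)(=O)C(F)(F)F
Why: soft enolisation and silylation should convert the phenol into its silyl ether and the aryl ketone (enolised far more readily than the lactones) into its silyl enol ether, so that step 6 meets no acidic O–H and no ketone enolate that could attack the neighbouring lactone by Baker–Venkataraman acyl transfer.

Step 4
Reactants: 7 ethyl 2-methyl-3-oxobutanoate; 8 methyl 3-methylbutanoate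
Product: 10 4-hydroxy-3-methyl-6-(2-methylpropyl)-2H-pyran-2-one, via ethyl 2,7-dimethyl-3,5-dioxooctanoate 9 (not isolated)
Conditions: 7 (2.0 equiv), LiN(i-Pr)2 (4.1 equiv), THF, −78 → 0 °C; 8 (1.0 equiv), 0 → 25 °C; aq. HCl; crude 9, DBU (1.1 equiv), PhMe, 110 °C
Reagents that add atoms: none
Why: γ-acylation of the β-keto ester dianion by the ester (crossed Claisen condensation at the more basic terminal carbanion), then DBU-promoted lactonisation of the 5-enol onto the ethyl ester, should give the 4-hydroxy-2-pyranone.

Step 5
Reactants: 10 4-hydroxy-3-methyl-6-(2-methylpropyl)-2H-pyran-2-one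
Product: 11 4-methoxy-3-methyl-6-(2-methylpropyl)-2H-pyran-2-one
Conditions: Me2SO4 (1.3 equiv), K2CO3 (2 equiv), acetone, reflux
Reagents that add atoms: dimethyl sulfate, COS(=O)(=O)OC
Why: Williamson-type O-methylation of the only hydroxyl of the pyranone, which fixes the future aryl methyl ether between the C-methyl carbon and the future acyl-bearing carbon before the arene exists; the 4-methoxy-2-pyranone is the usual product under these conditions.

Step 6
Reactants: 6 5-[(tert-butyldimethylsilyl)oxy]-6-{1-[(tert-butyldimethylsilyl)oxy]-3-methylbut-1-en-1-yl}-3,4,9,10-tetrahydro-2H,8H-pyrano[2,3-f]chromene-2,8-dione (1 equiv); 11 4-methoxy-3-methyl-6-(2-methylpropyl)-2H-pyran-2-one (2.5 equiv)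
Product: 14 1-{3,5-bis[[2,6-dihydroxy-4-methoxy-5-methyl-3-(3-methylbutanoyl)phenyl]methyl]-2,4,6-trihydroxyphenyl}-3-methylbutan-1-one, via open-chain bis(2-acyl lactone) 12 (not isolated), via bis-silylated trimer 13 (not isolated)
Conditions: LiN(i-Pr)2 (2.2 equiv), THF, −78 °C, 45 min; 11 in THF, −78 → 25 °C, 12 h; then 2 M HCl, THF/MeOH, 25 → 40 °C
Reagents that add atoms: none
Why: Proposed new method: two-directional anionic [4+2] benzannulation in which each lithium lactone enolate of 6 (the future C-4 of a terminal ring) adds to the lactone carbonyl C-2 of pyranone 11, the adduct collapses by opening the pyranone to the extended enolate of the isobutyl ketone (the open-chain 2-acyl lactones 12), and the α-carbon of that enolate (former pyranone C-5, held cis to the new ketone by the former ring double bond) attacks the aryl lactone carbonyl in a Claisen closure that expels the ring B phenoxide and aromatises to the acylphloroglucinol monomethyl ether. The closest known reaction types are the crossed Claisen acylation of ester enolates by lactones, the opening of 4-methoxy-2-pyranones at C-2 by alkoxides, the base-induced Claisen cyclisation of 3,5,7-triketo esters to acylphloroglucinols and the Staunton–Weinreb annulation of carbanions with 4-methoxy-2-pyranones, which however begins by conjugate addition at C-4. Each terminal ring closes in the 6-exo-trig mode by C–C bond formation between former pyranone C-5 and the lactone carbonyl, driven by aromatisation and phenoxide release, and no stereocentre survives because both lactone α-carbons become arene carbons. The selectivity needed is attack at pyranone C-2 rather than conjugate addition at C-4 or C-6 or deprotonation of the 6-CH2: C-4 is a tetrasubstituted, methoxy-donated carbon shielded by the C-3 methyl, C-6 is deactivated by the ring oxygen and carries a branched alkyl group, and a hard lithium enolate at −78 °C favours carbonyl addition. Complete enolisation of both lactones before 11 is added leaves no neutral lactone for self-condensation, and the silyl enol ether keeps the ring B ketone out of Baker–Venkataraman transfer. Aqueous HCl then hydrolyses the aryl silyl ether (activated by the ortho ketone) and the silyl enol ether of 13 to the phenol and the isovaleryl ketone of 14.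

**Compound list**
1 | benzene-1,3,5-triol (phloroglucinol) | Oc1cc(O)cc(O)c1 | starting material
2 | 3-methylbutanoyl chloride (isovaleryl chloride) | CC(C)CC(Cl)=O | starting material
3 | 3-methyl-1-(2,4,6-trihydroxyphenyl)butan-1-one | CC(C)CC(=O)c1c(O)cc(O)cc1O | intermediate
4 | prop-2-enoic acid (acrylic acid) | C=CC(=O)O | starting material
5 | 5-hydroxy-6-(3-methylbutanoyl)-3,4,9,10-tetrahydro-2H,8H-pyrano[2,3-f]chromene-2,8-dione (ring B with two fused dihydrocoumarin lactones) | CC(C)CC(=O)c1c(O)c2CCC(=O)Oc2c2CCC(=O)Oc12 | intermediate
6 | 5-[(tert-butyldimethylsilyl)oxy]-6-{1-[(tert-butyldimethylsilyl)oxy]-3-methylbut-1-en-1-yl}-3,4,9,10-tetrahydro-2H,8H-pyrano[2,3-f]chromene-2,8-dione (enol ether geometry not defined; either isomer serves) | CC(C)C=C(O[Si](C)(C)C(C)(C)C)c1c(O[Si](C)(C)C(C)(C)C)c2CCC(=O)Oc2c2CCC(=O)Oc12 | intermediate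
7 | ethyl 2-methyl-3-oxobutanoate | CCOC(=O)C(C)C(C)=O | starting material
8 | methyl 3-methylbutanoate | COC(=O)CC(C)C | starting material
9 | ethyl 2,7-dimethyl-3,5-dioxooctanoate (not isolated) | CCOC(=O)C(C)C(=O)CC(=O)CC(C)C | intermediate
10 | 4-hydroxy-3-methyl-6-(2-methylpropyl)-2H-pyran-2-one | CC(C)Cc1cc(O)c(C)c(=O)o1 | intermediate
11 | 4-methoxy-3-methyl-6-(2-methylpropyl)-2H-pyran-2-one | COc1cc(CC(C)C)oc(=O)c1C | intermediate
12 | compound 6 carrying a (2E)-3-methoxy-2,7-dimethyl-5-oxooct-2-enoyl group on each lactone α-carbon, C-3 and C-9 (not isolated; the two α-carbons are enolisable and undefined) | CC(C)C=C(O[Si](C)(C)C(C)(C)C)c1c(O[Si](C)(C)C(C)(C)C)c2CC(C(=O)\C(C)=C(OC)/CC(=O)CC(C)C)C(=O)Oc2c2CC(C(=O)\C(C)=C(OC)/CC(=O)CC(C)C)C(=O)Oc12 | intermediate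
13 | the target with its ring B ketone as tert-butyldimethylsilyl enol ether and the adjacent ring B hydroxyl as tert-butyldimethylsilyl ether (not isolated) | CC(C)C=C(O[Si](C)(C)C(C)(C)C)c1c(O[Si](C)(C)C(C)(C)C)c(Cc2c(O)c(C)c(OC)c(C(=O)CC(C)C)c2O)c(O)c(Cc2c(O)c(C)c(OC)c(C(=O)CC(C)C)c2O)c1O | intermediate
14 | 1-{3,5-bis[[2,6-dihydroxy-4-methoxy-5-methyl-3-(3-methylbutanoyl)phenyl]methyl]-2,4,6-trihydroxyphenyl}-3-methylbutan-1-one (CNP0158539.0) | COc1c(C)c(O)c(Cc2c(O)c(Cc3c(O)c(C)c(OC)c(C(=O)CC(C)C)c3O)c(O)c(C(=O)CC(C)C)c2O)c(O)c1C(=O)CC(C)C | target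

Total step count: 6. Longest linear sequence: 4 (steps 1, 2, 3, 6); the pyranone branch (steps 4, 5) joins at step 6.

**Steps most likely to fail**

Step 6 (proposed new method). The lactone enolate may add in conjugate fashion at pyranone C-4 with loss of methoxide, may be quenched by proton transfer from the pyranone 6-CH2, or the sequence may stall at the open-chain stage. The fallback sets out from 6 and comes back at 12, using an acyl donor that can react only at its carbonyl carbon. Compound 7 would be converted with HC(OMe)3 and catalytic H2SO4 into ethyl (E)-3-methoxy-2-methylbut-2-enoate F1 as its enol ether. F1 would be saponified (KOH, aqueous MeOH; acidification at 0 °C) to (E)-3-methoxy-2-methylbut-2-enoic acid F2 and then F2 would be turned with (COCl)2 into (E)-3-methoxy-2-methylbut-2-enoyl chloride F3 for the acylation. The bis-lithium enolate of 6 would be C-acylated with F3 (ester enolate acylation by an acid chloride) to the bis-acylated bis-lactone F4 which is compound 6 carrying a (2E)-3-methoxy-2-methylbut-2-enoyl group at C-3 and at C-9. The polyanion of F4 (excess LiN(i-Pr)2) would then be acylated at its two terminal γ-methyl groups with ester 8, as in the γ-acylation of step 4. This gives 12, which would be closed by the Claisen cyclisation and worked up with acid as in step 6.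

Step 2. The ring may be acylated instead of alkylated (chroman-4-one formation), acrylic acid may polymerise, or the reaction may stop after the first annulation because the first lactone deactivates the ring. The fallback sets out from 3 and comes back at 5. Compound 3 would be annulated twice with ethyl propiolate (Pd(OAc)2, CF3CO2H, 25 °C; hydroarylation then lactonisation) to 5-hydroxy-6-(3-methylbutanoyl)-2H,8H-pyrano[2,3-f]chromene-2,8-dione F5 as the bis-coumarin. The two coumarin C=C bonds of F5 would then be hydrogenated (H2, Pd/C, EtOAc, 25 °C) to give 5.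

Step 3. Silylation may be incomplete or unselective (silyl ketene acetal formation at the lactones), or the enol silyl ether may be lost before the enolates are formed, exposing the ketone to enolisation and acyl transfer. The fallback sets out from 1 and comes back at 14; it dispenses with ketone masking by introducing the ring B acyl group last. Compound 1 would be annulated with two equivalents of 4 as in step 2 to 5-hydroxy-3,4,9,10-tetrahydro-2H,8H-pyrano[2,3-f]chromene-2,8-dione F6 and then F6 would be silylated (TBSCl, imidazole, DMF) to 5-[(tert-butyldimethylsilyl)oxy]-3,4,9,10-tetrahydro-2H,8H-pyrano[2,3-f]chromene-2,8-dione F7 as the only protected intermediate. F7 would be annulated with 11 as in step 6, with the same acidic work-up, to 2,4-bis{[2,6-dihydroxy-4-methoxy-5-methyl-3-(3-methylbutanoyl)phenyl]methyl}benzene-1,3,5-triol F8 as the deacyl trimer. F8 would then be C-acylated at its single free ring position with 2 (TiCl4, CH2Cl2, 0 → 25 °C, Friedel–Crafts acylation; AlCl3 is avoided because it would cleave the methyl ethers ortho to the ketones) to give 14.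

**Further compounds**
F1 | step 6 | ethyl (E)-3-methoxy-2-methylbut-2-enoate | CCOC(=O)/C(C)=C(\C)OC
F2 | step 6 | (E)-3-methoxy-2-methylbut-2-enoic acid | OC(=O)/C(C)=C(\C)OC
F3 | step 6 | (E)-3-methoxy-2-methylbut-2-enoyl chloride | ClC(=O)/C(C)=C(\C)OC
F4 | step 6 | bis-acylated bis-lactone: compound 6 carrying a (2E)-3-methoxy-2-methylbut-2-enoyl group at C-3 and at C-9 | CC(C)C=C(O[Si](C)(C)C(C)(C)C)c1c(O[Si](C)(C)C(C)(C)C)c2CC(C(=O)\C(C)=C(OC)/C)C(=O)Oc2c2CC(C(=O)\C(C)=C(OC)/C)C(=O)Oc12
F5 | step 2 | 5-hydroxy-6-(3-methylbutanoyl)-2H,8H-pyrano[2,3-f]chromene-2,8-dione | CC(C)CC(=O)c1c(O)c2ccc(=O)oc2c2ccc(=O)oc12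
F6 | step 3 | 5-hydroxy-3,4,9,10-tetrahydro-2H,8H-pyrano[2,3-f]chromene-2,8-dione | c1c(O)c2CCC(=O)Oc2c2CCC(=O)Oc12
F7 | step 3 | 5-[(tert-butyldimethylsilyl)oxy]-3,4,9,10-tetrahydro-2H,8H-pyrano[2,3-f]chromene-2,8-dione | c1c(O[Si](C)(C)C(C)(C)C)c2CCC(=O)Oc2c2CCC(=O)Oc12
F8 | step 3 | 2,4-bis{[2,6-dihydroxy-4-methoxy-5-methyl-3-(3-methylbutanoyl)phenyl]methyl}benzene-1,3,5-triol | Oc1cc(O)c(Cc2c(O)c(C)c(OC)c(C(=O)CC(C)C)c2O)c(O)c1Cc1c(O)c(C)c(OC)c(C(=O)CC(C)C)c1O
A1 | direct plan | 2-methylbenzene-1,3,5-triol (2,4,6-trihydroxytoluene) | Cc1c(O)cc(O)cc1O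
A2 | direct plan | 3-methyl-1-(2,4,6-trihydroxy-3-methylphenyl)butan-1-one | CC(C)CC(=O)c1c(O)cc(O)c(C)c1O
A3 | direct plan | 1-(4,6-dihydroxy-2-methoxy-3-methylphenyl)-3-methylbutan-1-one | CC(C)CC(=O)c1c(O)cc(O)c(C)c1OC
A4 | direct plan | 2,4,6-trihydroxybenzene-1,3-dicarbaldehyde | O=Cc1c(O)cc(O)c(C=O)c1O
A5 | direct plan | 2,4,6-trihydroxy-5-(3-methylbutanoyl)benzene-1,3-dicarbaldehyde | CC(C)CC(=O)c1c(O)c(C=O)c(O)c(C=O)c1O
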